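**Strategy.** The route rests on disconnecting the bond between the ring stereocentre C4 (ring numbered from the CH2OH-bearing carbon C1) and C2′ of the 6-methylhepta-1,5-dien-2-yl group. C4 lies β to C2, the olefinic CH of the C1=C2 allylic alcohol in the 14-membered ring, so C2 is treated as a latent carbonyl. A rhodium/chiral-diene-catalysed 1,4-addition of a 1,1-disubstituted alkenylboronate to an acyclic (E)-enamide, whose carbonyl is the future C2, forms this bond. It joins the C8 unit to the chain holding thirteen ring carbons and sets the only stereocentre. The same carbonyl, as the aldehyde, then closes the ring by intramolecular Horner–Wadsworth–Emmons olefination onto C1.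

Key step: step 9

Remark: locants C1–C14 are the ring atoms of the target (C1 bears CH2OH, C4 is the stereocentre, C7 and C11 bear methyl). The sense of induction of the diene ligand in step 9 is to be assigned on a model enamide and the antipode chosen that gives (R). The phosphonate-bearing carbon of 23–25 is carried as an epimeric mixture, because step 12 removes that centre.

Step 1
Reactants: 1 5-bromo-2-methylpent-2-ene; 2 propyne; 3 oxirane
Product: 6 (3Z)-4,8-dimethylnona-3,7-dien-1-ol, via Grignard reagent 4 (not isolated), via alkenylcopper 5 (not isolated)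
Conditions: Mg, Et2O; CuBr·SMe2, Et2O/Me2S, −45 °C; 2, −25 °C; pent-1-ynyllithium (from pent-1-yne, n-BuLi), then 3, −78 → −20 °C; aq NH4Cl
Reagents that add atoms: none
Why: Normant syn-carbocupration of propyne puts copper and the new alkyl group cis, and the (Z)-alkenylcopper (as its mixed pentynyl cuprate) opens oxirane with retention, which fixes the Z C11=C12 alkene and supplies C13 and C14.

Step 2
Reactants: 6 (3Z)-4,8-dimethylnona-3,7-dien-1-ol
Product: 7 (6Z)-9-chloro-2,6-dimethylnona-2,6-diene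
Conditions: PPh3, CCl4, CH2Cl2, rt → 40 °C
Reagents that add atoms: tetrachloromethane ClC(Cl)(Cl)Cl
Why: Appel chlorination (SN2 on the oxyphosphonium) gives a primary chloride that should be inert to the Grignard, metathesis and rhodium steps and serves later as the alkylating handle.

Step 3
Reactants: 7 (6Z)-9-chloro-2,6-dimethylnona-2,6-diene
Product: 8 (2E,6Z)-9-chloro-2,6-dimethylnona-2,6-dien-1-ol
Conditions: SeO2 (cat.), t-BuOOH, salicylic acid (cat.), CH2Cl2, 0 °C → rt, stopped at partial conversion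
Reagents that add atoms: selenium dioxide O=[Se]=O; tert-butyl hydroperoxide CC(C)(C)OO
Why: Riley allylic oxidation in the Sharpless catalytic mode (ene reaction, then [2,3]-shift) prefers the terminal isopropylidene unit and its (E)-methyl group, so the E C7=C8 alkene with an oxygenated C6 should result.

Step 4
Reactants: 8 (2E,6Z)-9-chloro-2,6-dimethylnona-2,6-dien-1-ol
Product: 9 (2E,6Z)-1-bromo-9-chloro-2,6-dimethylnona-2,6-diene
Conditions: PBr3, pyridine (cat.), Et2O, −10 °C
Reagents that add atoms: phosphorus tribromide BrP(Br)Br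
Why: bromination of the primary allylic alcohol via its phosphite ester (SN2) should keep the E geometry and leave the alkyl chloride untouched.

Step 5
Reactants: 9 (2E,6Z)-1-bromo-9-chloro-2,6-dimethylnona-2,6-diene; 10 allylmagnesium bromide
Product: 11 (5E,9Z)-12-chloro-5,9-dimethyldodeca-1,5,9-triene
Conditions: THF/Et2O, −20 → 0 °C
Reagents that add atoms: none
Why: allyl–allyl coupling by SN2 attack of the Grignard reagent at the unhindered primary allylic CH2 forms the C5–C6 bond, the unactivated alkyl chloride being far less reactive.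

Step 6
Reactants: 11 (5E,9Z)-12-chloro-5,9-dimethyldodeca-1,5,9-triene; 12 N-methoxy-N-methylprop-2-enamide
Product: 13 (2E,6E,10Z)-13-chloro-N-methoxy-N,6,10-trimethyltrideca-2,6,10-trienamide
Conditions: Hoveyda–Grubbs II (5 mol %), 12 (3 equiv), CH2Cl2, 40 °C
Reagents that add atoms: none
Why: olefin cross-metathesis of the only monosubstituted alkene with the electron-poor acrylamide should give the (E)-enamide, the trisubstituted alkenes reacting much more slowly.

Step 7
Reactants: 14 6-methylhept-5-en-2-one; 15 2,4,6-tri(propan-2-yl)benzenesulfonohydrazide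
Product: 16 N′-[(2E)-6-methylhept-5-en-2-ylidene]-2,4,6-tri(propan-2-yl)benzenesulfonohydrazide
Conditions: MeOH, HCl (cat.), rt
Reagents that add atoms: none
Why: acid-catalysed condensation gives the (E)-arylsulfonylhydrazone needed for the Shapiro reaction.

Step 8
Reactants: 16 N′-[(2E)-6-methylhept-5-en-2-ylidene]-2,4,6-tri(propan-2-yl)benzenesulfonohydrazide; 17 2-isopropoxy-4,4,5,5-tetramethyl-1,3,2-dioxaborolane
Product: 19 4,4,5,5-tetramethyl-2-(6-methylhepta-1,5-dien-2-yl)-1,3,2-dioxaborolane, via alkenyllithium 18 (not isolated)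
Conditions: n-BuLi (2.2 equiv), TMEDA, THF/hexane, −78 → 0 °C; 17, −78 °C → rt; aq NH4Cl
Reagents that add atoms: none
Why: Shapiro reaction: the dianion forms at the methyl group syn to the sulfonamide nitrogen, loss of sulfinate and N2 gives the 2-lithio-1-alkene regioselectively, and the borate ester traps it.

Step 9
Reactants: 13 (2E,6E,10Z)-13-chloro-N-methoxy-N,6,10-trimethyltrideca-2,6,10-trienamide; 19 4,4,5,5-tetramethyl-2-(6-methylhepta-1,5-dien-2-yl)-1,3,2-dioxaborolane
Product: 20 (3R,6E,10Z)-13-chloro-N-methoxy-N,6,10-trimethyl-3-(6-methylhepta-1,5-dien-2-yl)trideca-6,10-dienamide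
Conditions: 19 (2.5 equiv), [RhCl(C2H4)2]2 (2.5 mol %), 2,5-diphenylbicyclo[2.2.2]octa-2,5-diene (Ph-bod*, one antipode, 5.5 mol %), KOH (0.3 equiv), 1,4-dioxane/H2O 10:1, 40 °C
Reagents that add atoms: none
Why: The alkenyl group passes from boron to a Rh(I)–OH species, the (E)-enamide 13 coordinates and inserts into the Rh–C bond so that the alkenyl carbon lands on C3 (β), and water protonates the resulting oxa-π-allyl rhodium and regenerates Rh–OH. The closest known reaction type is the Hayashi–Miyaura rhodium/chiral-diene-catalysed asymmetric 1,4-addition of organoboron reagents to acyclic α,β-unsaturated Weinreb amides and esters, used here with a 1,1-disubstituted alkenylboronate. No ring is closed. The new stereocentre (the future C4) is controlled by the C2-symmetric diene on rhodium, which discriminates the enantiofaces of the bound enamide; the antipode is chosen that delivers the alkenyl group to the Re face of C3, which corresponds to (R). The step needs 1,4- over 1,2-addition and selection of one C=C bond out of five: the Weinreb amide resists 1,2-attack and only the conjugated electron-poor alkene binds and inserts, while the trisubstituted alkenes and the primary chloride are spectators. Protodeboronation of the hindered boronate is offset by its excess.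

Step 10
Reactants: 20 (3R,6E,10Z)-13-chloro-N-methoxy-N,6,10-trimethyl-3-(6-methylhepta-1,5-dien-2-yl)trideca-6,10-dienamide; 21 triethyl phosphonoacetate
Product: 23 ethyl (5Z,9E,13R)-2-(diethoxyphosphoryl)-15-[methoxy(methyl)amino]-6,10-dimethyl-13-(6-methylhepta-1,5-dien-2-yl)-15-oxopentadeca-5,9-dienoate, via sodium phosphonoacetate 22 (not isolated)
Conditions: 21 (3 equiv), NaH, DMF, 0 °C; then 20, NaI (cat.), 70 °C
Reagents that add atoms: none
Why: SN2 C-alkylation of the stabilised phosphonoacetate carbanion by the primary chloride (iodide catalysis) installs C1 with its ester and phosphonate; the weakly basic anion should leave the Weinreb amide and the β-stereocentre untouched.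

Step 11
Reactants: 23 ethyl (5Z,9E,13R)-2-(diethoxyphosphoryl)-15-[methoxy(methyl)amino]-6,10-dimethyl-13-(6-methylhepta-1,5-dien-2-yl)-15-oxopentadeca-5,9-dienoate
Product: 25 ethyl (5Z,9E,13R)-2-(diethoxyphosphoryl)-6,10-dimethyl-13-(6-methylhepta-1,5-dien-2-yl)-15-oxopentadeca-5,9-dienoate, via sodium enolate 24 (not isolated)
Conditions: NaHMDS (1.05 equiv), THF, −78 °C; DIBAL-H (1.3 equiv), −78 °C; AcOH, then aq Rochelle salt
Reagents that add atoms: none
Why: the phosphonoacetate is first masked as its sodium enolate, which hydride does not reduce, so DIBAL-H should reduce only the Weinreb amide to the chelated hemiaminal that releases the aldehyde on work-up (Weinreb reduction).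

Step 12
Reactants: 25 ethyl (5Z,9E,13R)-2-(diethoxyphosphoryl)-6,10-dimethyl-13-(6-methylhepta-1,5-dien-2-yl)-15-oxopentadeca-5,9-dienoate
Product: 26 ethyl (1E,4R,7E,11Z)-7,11-dimethyl-4-(6-methylhepta-1,5-dien-2-yl)cyclotetradeca-1,7,11-triene-1-carboxylate
Conditions: LiCl, DBU, MeCN, rt, slow addition to 1 mM final concentration
Reagents that add atoms: none
Why: intramolecular Horner–Wadsworth–Emmons olefination (Masamune–Roush conditions, high dilution) closes the 14-membered ring at C1=C2, and the stabilised α-alkyl phosphonate should give the (E)-enoate with C3 trans to the ester.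

Step 13
Reactants: 26 ethyl (1E,4R,7E,11Z)-7,11-dimethyl-4-(6-methylhepta-1,5-dien-2-yl)cyclotetradeca-1,7,11-triene-1-carboxylate
Product: 27 [(1E,4R,7E,11Z)-7,11-dimethyl-4-(6-methylhepta-1,5-dien-2-yl)cyclotetradeca-1,7,11-trien-1-yl]methanol
Conditions: DIBAL-H (3 equiv), CH2Cl2, −78 → 0 °C; aq Rochelle salt
Reagents that add atoms: none
Why: 1,2-reduction of the α,β-unsaturated ester by DIBAL-H gives the allylic alcohol without affecting the isolated alkenes or the stereocentre.

**Compound list**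

1 | 5-bromo-2-methylpent-2-ene | CC(C)=CCCBr | starting material
2 | propyne | CC#C | starting material
3 | oxirane | C1CO1 | starting material
4 | (4-methylpent-3-en-1-yl)magnesium bromide | CC(C)=CCC[Mg]Br | intermediate
5 | [(1Z)-2,6-dimethylhepta-1,5-dien-1-yl]copper | CC(C)=CCC/C(C)=C\[Cu] | intermediate
6 | (3Z)-4,8-dimethylnona-3,7-dien-1-ol | CC(C)=CCC/C(C)=C\CCO | intermediate
7 | (6Z)-9-chloro-2,6-dimethylnona-2,6-diene | CC(C)=CCC/C(C)=C\CCCl | intermediate
8 | (2E,6Z)-9-chloro-2,6-dimethylnona-2,6-dien-1-ol | OC/C(C)=C/CC/C(C)=C\CCCl | intermediate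
9 | (2E,6Z)-1-bromo-9-chloro-2,6-dimethylnona-2,6-diene | BrC/C(C)=C/CC/C(C)=C\CCCl | intermediate
10 | allylmagnesium bromide | C=CC[Mg]Br | starting material
11 | (5E,9Z)-12-chloro-5,9-dimethyldodeca-1,5,9-triene | C=CCC/C(C)=C/CC/C(C)=C\CCCl | intermediate
12 | N-methoxy-N-methylprop-2-enamide | C=CC(=O)N(C)OC | starting material
13 | (2E,6E,10Z)-13-chloro-N-methoxy-N,6,10-trimethyltrideca-2,6,10-trienamide | CON(C)C(=O)/C=C/CC/C(C)=C/CC/C(C)=C\CCCl | intermediate
14 | 6-methylhept-5-en-2-one | CC(=O)CCC=C(C)C | starting material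
15 | 2,4,6-tri(propan-2-yl)benzenesulfonohydrazide | CC(C)c1cc(C(C)C)c(S(=O)(=O)NN)c(C(C)C)c1 | starting material
16 | N′-[(2E)-6-methylhept-5-en-2-ylidene]-2,4,6-tri(propan-2-yl)benzenesulfonohydrazide | C/C(CCC=C(C)C)=N\NS(=O)(=O)c1c(C(C)C)cc(C(C)C)cc1C(C)C | intermediate
17 | 2-isopropoxy-4,4,5,5-tetramethyl-1,3,2-dioxaborolane | CC(C)OB1OC(C)(C)C(C)(C)O1 | starting material
18 | (6-methylhepta-1,5-dien-2-yl)lithium | [Li]C(=C)CCC=C(C)C | intermediate
19 | 4,4,5,5-tetramethyl-2-(6-methylhepta-1,5-dien-2-yl)-1,3,2-dioxaborolane | C=C(CCC=C(C)C)B1OC(C)(C)C(C)(C)O1 | intermediate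
20 | (3R,6E,10Z)-13-chloro-N-methoxy-N,6,10-trimethyl-3-(6-methylhepta-1,5-dien-2-yl)trideca-6,10-dienamide | C=C(CCC=C(C)C)[C@@H](CC(=O)N(C)OC)CC/C(C)=C/CC/C(C)=C\CCCl | intermediate
21 | triethyl phosphonoacetate | CCOC(=O)CP(=O)(OCC)OCC | starting material
22 | sodium salt of triethyl phosphonoacetate | CCOC(=O)[CH-]P(=O)(OCC)OCC.[Na+] | intermediate
23 | ethyl (5Z,9E,13R)-2-(diethoxyphosphoryl)-15-[methoxy(methyl)amino]-6,10-dimethyl-13-(6-methylhepta-1,5-dien-2-yl)-15-oxopentadeca-5,9-dienoate (C2 epimers) | C=C(CCC=C(C)C)[C@@H](CC(=O)N(C)OC)CC/C(C)=C/CC/C(C)=C\CCC(C(=O)OCC)P(=O)(OCC)OCC | intermediate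
24 | sodium enolate of 23 | C=C(CCC=C(C)C)[C@@H](CC(=O)N(C)OC)CC/C(C)=C/CC/C(C)=C\CC[C-](C(=O)OCC)P(=O)(OCC)OCC.[Na+] | intermediate
25 | ethyl (5Z,9E,13R)-2-(diethoxyphosphoryl)-6,10-dimethyl-13-(6-methylhepta-1,5-dien-2-yl)-15-oxopentadeca-5,9-dienoate (C2 epimers) | C=C(CCC=C(C)C)[C@@H](CC=O)CC/C(C)=C/CC/C(C)=C\CCC(C(=O)OCC)P(=O)(OCC)OCC | intermediate
26 | ethyl (1E,4R,7E,11Z)-7,11-dimethyl-4-(6-methylhepta-1,5-dien-2-yl)cyclotetradeca-1,7,11-triene-1-carboxylate | C=C(CCC=C(C)C)[C@H]1C/C=C(/C(=O)OCC)CC/C=C(/C)CC/C=C(\C)CC1 | intermediate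
27 | [(1E,4R,7E,11Z)-7,11-dimethyl-4-(6-methylhepta-1,5-dien-2-yl)cyclotetradeca-1,7,11-trien-1-yl]methanol | C=C(CCC=C(C)C)[C@H]1C/C=C(/CO)CC/C=C(/C)CC/C=C(\C)CC1 | target

**Step count.** Total: 13 steps. Longest linear sequence: 11 steps (steps 1–6 and 9–13); steps 7 and 8 prepare the boronate.

**Steps most likely to fail**

1. Step 9. The hindered α-branched alkenyl-rhodium may transmetalate and insert slowly, so that protodeboronation takes over, or the ligand may not discriminate the two faces of the enamide well enough. The fallback uses an auxiliary-controlled cuprate addition; it sets out from 11 and comes back at 20. (S)-4-Phenyloxazolidin-2-one is N-acylated (n-BuLi, acryloyl chloride) to (S)-3-acryloyl-4-phenyloxazolidin-2-one F1. Cross-metathesis of F1 with 11 gives (S)-3-[(2E,6E,10Z)-13-chloro-6,10-dimethyltrideca-2,6,10-trienoyl]-4-phenyloxazolidin-2-one F2. The alkenyllithium 18 is converted into its magnesium cuprate (MgBr2·OEt2, CuBr·SMe2, THF/Me2S, −78 → −20 °C) and added to F2; in the chelated s-cis imide the phenyl group should shield one face and give (S)-3-[(3R,6E,10Z)-13-chloro-6,10-dimethyl-3-(6-methylhepta-1,5-dien-2-yl)trideca-6,10-dienoyl]-4-phenyloxazolidin-2-one F3. Transamidation (MeONHMe·HCl, AlMe3, CH2Cl2) then gives 20.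

2. Step 12. Intermolecular olefination may compete with ring closure, and the ring-forming transition state may erode the E selectivity. The fallback closes the ring at C1–C14 by alkylation and sets the alkene geometry afterwards; it sets out from 20 and comes back at 26. Acylation of the lithium enolate of ethyl acetate (LDA, THF, −78 °C) with 20 gives ethyl (5R,8E,12Z)-15-chloro-8,12-dimethyl-5-(6-methylhepta-1,5-dien-2-yl)-3-oxopentadeca-8,12-dienoate F4. High-dilution C-alkylation (NaI, Cs2CO3, MeCN, 70 °C) gives ethyl (4R,7E,11Z)-7,11-dimethyl-4-(6-methylhepta-1,5-dien-2-yl)-2-oxocyclotetradeca-7,11-diene-1-carboxylate F5. Chelate-controlled triflation (aq LiOH, Tf2O, toluene, 5 °C) gives the (Z)-enol triflate, ethyl (1Z,4R,7E,11Z)-7,11-dimethyl-4-(6-methylhepta-1,5-dien-2-yl)-2-(trifluoromethylsulfonyloxy)cyclotetradeca-1,7,11-triene-1-carboxylate F6. Palladium-catalysed reduction with retention (Pd(OAc)2, PPh3, Et3SiH, DMF) then gives 26.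

3. Step 11. Masking of the phosphonoacetate as its enolate may be incomplete, so that its ester is reduced too, or the aldehyde may be over-reduced. The fallback replaces the chemoselective reduction by a protecting-group sequence; it sets out from 20 and comes back at 25. DIBAL-H reduction of 20 (THF, −78 °C) gives (3R,6E,10Z)-13-chloro-6,10-dimethyl-3-(6-methylhepta-1,5-dien-2-yl)trideca-6,10-dienal F7. Acetalisation (HC(OMe)3, PPTS, MeOH) gives (3Z,7E,11R)-1-chloro-13,13-dimethoxy-4,8-dimethyl-11-(6-methylhepta-1,5-dien-2-yl)trideca-3,7-diene F8. Alkylation of 22 with F8 (NaI, DMF, 70 °C) gives ethyl (5Z,9E,13R)-2-(diethoxyphosphoryl)-15,15-dimethoxy-6,10-dimethyl-13-(6-methylhepta-1,5-dien-2-yl)pentadeca-5,9-dienoate F9. Mild hydrolysis (PPTS, acetone/H2O) then gives 25.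

Further compounds
F1 | step 9 | (S)-3-acryloyl-4-phenyloxazolidin-2-one | C=CC(=O)N1[C@@H](c2ccccc2)COC1=O
F2 | step 9 | (S)-3-[(2E,6E,10Z)-13-chloro-6,10-dimethyltrideca-2,6,10-trienoyl]-4-phenyloxazolidin-2-one | O=C(/C=C/CC/C(C)=C/CC/C(C)=C\CCCl)N1[C@@H](c2ccccc2)COC1=O
F3 | step 9 | (S)-3-[(3R,6E,10Z)-13-chloro-6,10-dimethyl-3-(6-methylhepta-1,5-dien-2-yl)trideca-6,10-dienoyl]-4-phenyloxazolidin-2-one | C=C(CCC=C(C)C)[C@@H](CC(=O)N1[C@@H](c2ccccc2)COC1=O)CC/C(C)=C/CC/C(C)=C\CCCl
F4 | step 12 | ethyl (5R,8E,12Z)-15-chloro-8,12-dimethyl-5-(6-methylhepta-1,5-dien-2-yl)-3-oxopentadeca-8,12-dienoate | C=C(CCC=C(C)C)[C@@H](CC(=O)CC(=O)OCC)CC/C(C)=C/CC/C(C)=C\CCCl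
F5 | step 12 | ethyl (4R,7E,11Z)-7,11-dimethyl-4-(6-methylhepta-1,5-dien-2-yl)-2-oxocyclotetradeca-7,11-diene-1-carboxylate (C1 epimers) | C=C(CCC=C(C)C)[C@H]1CC(=O)C(C(=O)OCC)CC/C=C(/C)CC/C=C(\C)CC1
F6 | step 12 | ethyl (1Z,4R,7E,11Z)-7,11-dimethyl-4-(6-methylhepta-1,5-dien-2-yl)-2-(trifluoromethylsulfonyloxy)cyclotetradeca-1,7,11-triene-1-carboxylate | C=C(CCC=C(C)C)[C@H]1C/C(OS(=O)(=O)C(F)(F)F)=C(/C(=O)OCC)CC/C=C(/C)CC/C=C(\C)CC1
F7 | step 11 | (3R,6E,10Z)-13-chloro-6,10-dimethyl-3-(6-methylhepta-1,5-dien-2-yl)trideca-6,10-dienal | C=C(CCC=C(C)C)[C@@H](CC=O)CC/C(C)=C/CC/C(C)=C\CCCl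
F8 | step 11 | (3Z,7E,11R)-1-chloro-13,13-dimethoxy-4,8-dimethyl-11-(6-methylhepta-1,5-dien-2-yl)trideca-3,7-diene | C=C(CCC=C(C)C)[C@@H](CC(OC)OC)CC/C(C)=C/CC/C(C)=C\CCCl
F9 | step 11 | ethyl (5Z,9E,13R)-2-(diethoxyphosphoryl)-15,15-dimethoxy-6,10-dimethyl-13-(6-methylhepta-1,5-dien-2-yl)pentadeca-5,9-dienoate (C2 epimers) | C=C(CCC=C(C)C)[C@@H](CC(OC)OC)CC/C(C)=C/CC/C(C)=C\CCC(C(=O)OCC)P(=O)(OCC)OCC
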